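**Plan**

- Retrosynthesis: the MOM group and the C7 propenyl C=C are removed first (back to a C7 aldehyde). The two dioxane C–O bonds O1–C2 and C4a–O4 are then cut together, giving a bromophenol (ring A) and a cis aryl methyl epoxide (ring C). The epoxide goes back to a (Z)-propenylarene, and this to an aryl bromide and (Z)-propenylboronic acid.
- Enabling feature (numbering O1–C2(aryl)–C3(methyl)–O4 in ring B, C4a/C8a at the fusion, OMe on C5, side chain on C7): C4a is para to C7, so a C7 formyl group activates a C4a–Br bond for displacement by the C3 oxygen. The phenol oxygen on the adjacent C8a (O1) is placed to open the epoxide at the benzylic C2.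
- Forward: rings A and C are bought as arenes. Ring B is the only ring made, in step 5, by epoxide opening and O-arylation in one flask. The C7 aldehyde is then converted into the (E)-propenyl group and the phenol is freed last.
- Stereochemistry: C3 (R) comes from the catalyst-controlled epoxidation of the Z-alkene and is not touched again. C2 (R) comes from SN2 inversion at the benzylic epoxide carbon, which maps the cis-epoxide onto the trans-dioxane. The E-alkene comes from the Julia–Kocienski olefination.

Key step: step 5

Remark: 4-bromo-2,6-dimethoxyphenol, (Z)-prop-1-en-1-ylboronic acid, 4-bromo-3,5-dimethoxybenzaldehyde and 1-phenyl-1H-tetrazole-5-thiol are taken to be catalogue compounds; the dioxane numbering above is used for all intermediates.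

**Route**

Step 1
Reactants: 1 4-bromo-2,6-dimethoxyphenol
Product: 2 5-bromo-1,3-dimethoxy-2-(methoxymethoxy)benzene
Conditions: NaH, MOMCl, THF/DMF, 0 °C to rt
Reagents that add atoms: chloromethyl methyl ether, COCCl
Why: Williamson-type O-alkylation of the sodium phenoxide with the small, reactive chloromethyl ether should protect even this di-ortho-substituted phenol as a MOM acetal that is stable to all the basic steps that follow.

Step 2
Reactants: 2 5-bromo-1,3-dimethoxy-2-(methoxymethoxy)benzene; 3 (Z)-prop-1-en-1-ylboronic acid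
Product: 4 1,3-dimethoxy-2-(methoxymethoxy)-5-[(Z)-prop-1-en-1-yl]benzene
Conditions: Pd(dppf)Cl2 (3 mol %), K2CO3, 1,4-dioxane/H2O, 80 °C
Reagents that add atoms: none
Why: Suzuki–Miyaura coupling of an unhindered aryl bromide with an alkenylboronic acid proceeds with retention of alkene geometry, so the Z-propenyl group should be transferred intact.

Step 3
Reactants: 4 1,3-dimethoxy-2-(methoxymethoxy)-5-[(Z)-prop-1-en-1-yl]benzene
Product: 5 (2S,3R)-2-[3,5-dimethoxy-4-(methoxymethoxy)phenyl]-3-methyloxirane (cis)
Conditions: (S,S)-[N,N'-bis(3,5-di-tert-butylsalicylidene)-1,2-cyclohexanediaminato]MnCl (5 mol %), 4-phenylpyridine N-oxide (20 mol %), aq NaOCl (pH 11.3, Na2HPO4), CH2Cl2, 0 °C; filtration through Et3N-deactivated SiO2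
Reagents that add atoms: sodium hypochlorite, [Na+].[O-]Cl
Why: Jacobsen–Katsuki epoxidation has cis aryl alkyl alkenes as its best substrate class, and the (S,S)-catalyst should deliver oxygen to the same face as with cis-β-methylstyrene and indene, setting the benzylic carbon as S and the methyl-bearing carbon as R in one event, while the basic medium spares the MOM group and the acid-labile epoxide.

Step 4
Reactants: 6 4-bromo-3,5-dimethoxybenzaldehyde
Product: 7 4-bromo-3-hydroxy-5-methoxybenzaldehyde
Conditions: BBr3 (1.3 equiv), CH2Cl2, −78 to 0 °C; H2O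
Reagents that add atoms: none
Why: Lewis acid cleavage of an aryl methyl ether (BBr3 demethylation) on a substrate whose two methoxy groups are equivalent by symmetry can give only one monophenol, and limiting reagent and temperature should stop the reaction after the first cleavage, unreacted 6 being recyclable.

Step 5
Reactants: 7 4-bromo-3-hydroxy-5-methoxybenzaldehyde; 5 (2S,3R)-2-[3,5-dimethoxy-4-(methoxymethoxy)phenyl]-3-methyloxirane
Product: 9 (2R,3R)-2-[3,5-dimethoxy-4-(methoxymethoxy)phenyl]-5-methoxy-3-methyl-2,3-dihydro-1,4-benzodioxine-7-carbaldehyde, via ring-opened C3 cesium alkoxide 8 (not isolated)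
Conditions: Cs2CO3 (2.5 equiv), CuI (10 mol %), 1,10-phenanthroline (20 mol %), DMF, 80 °C then 110 °C, Ar
Reagents that add atoms: none
Why: Cs2CO3 forms the phenoxide of 7 (the future O1), which opens the cis-epoxide 5 by SN2 attack at the benzylic carbon to give the C3 alkoxide 8; this alkoxide then displaces the C4a bromide, either through a Meisenheimer adduct or through an Ullmann-type cycle of monovalent copper, so that O1–C2 and C4a–O4 form in one flask. The closest known reaction type is the base-mediated opening of epoxides by 2-halophenols followed in the same pot by copper-catalysed intramolecular O-arylation to 2,3-dihydro-1,4-benzodioxines. Ring B closes as a six-membered ring by ipso attack of the C3 oxygen on C4a (6-exo-trig at the arene carbon), with C3 untouched. The new C2 stereocenter is set by backside attack with inversion of the (2S) epoxide carbon, giving 2R, while C3 keeps the R configuration from step 3, so the cis-epoxide should give the trans-dioxane. The step needs benzylic regioselectivity in the opening, secured by the electron-rich 4-alkoxy-3,5-dimethoxyphenyl group on C2, and closure at C4a without Smiles-type scrambling at C8a, secured by the formyl group being para to C4a and only meta to C8a.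

Step 6
Reactants: 10 1-phenyl-1H-tetrazole-5-thiol
Product: 11 5-(ethylsulfanyl)-1-phenyl-1H-tetrazole
Conditions: EtI, K2CO3, acetone, rt
Reagents that add atoms: iodoethane, CCI
Why: SN2 S-alkylation of the soft tetrazole thiolate with a primary iodide is a routine first step towards Julia–Kocienski sulfones.

Step 7
Reactants: 11 5-(ethylsulfanyl)-1-phenyl-1H-tetrazole
Product: 12 5-(ethylsulfonyl)-1-phenyl-1H-tetrazole
Conditions: H2O2 (30% aq), (NH4)6Mo7O24·4H2O (cat.), EtOH, 0 °C to rt
Reagents that add atoms: hydrogen peroxide, OO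
Why: Molybdate-catalysed peroxide oxidation takes the sulfide through the sulfoxide to the sulfone, the standard preparation of 1-phenyltetrazolyl sulfones.

Step 8
Reactants: 9 (2R,3R)-2-[3,5-dimethoxy-4-(methoxymethoxy)phenyl]-5-methoxy-3-methyl-2,3-dihydro-1,4-benzodioxine-7-carbaldehyde; 12 5-(ethylsulfonyl)-1-phenyl-1H-tetrazole
Product: 13 (2R,3R)-2-[3,5-dimethoxy-4-(methoxymethoxy)phenyl]-5-methoxy-3-methyl-7-[(E)-prop-1-en-1-yl]-2,3-dihydro-1,4-benzodioxine
Conditions: KN(SiMe3)2, DME, −60 °C to rt
Reagents that add atoms: none
Why: Julia–Kocienski olefination (addition of the metalated sulfone, Smiles rearrangement, loss of SO2 and the tetrazolone) of a non-enolisable aryl aldehyde with a 1-phenyltetrazolyl sulfone and a potassium base in DME should give the E-alkene, and no proton at C2 or C3 is acidic enough to be touched.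

Step 9
Reactants: 13 (2R,3R)-2-[3,5-dimethoxy-4-(methoxymethoxy)phenyl]-5-methoxy-3-methyl-7-[(E)-prop-1-en-1-yl]-2,3-dihydro-1,4-benzodioxine
Product: 14 4-[(2R,3R)-5-methoxy-3-methyl-7-[(E)-prop-1-en-1-yl]-2,3-dihydro-1,4-benzodioxin-2-yl]-2,6-dimethoxyphenol
Conditions: 2 M aq HCl, MeOH/THF, rt to 40 °C
Reagents that add atoms: none
Why: Acid-catalysed solvolysis of the phenolic MOM acetal occurs under dilute acid near room temperature, conditions that the diaryl-type ether bonds of the trans-dioxane and the conjugated E-propenyl group should tolerate.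

**Compound list**

1 | 4-bromo-2,6-dimethoxyphenol | COc1cc(Br)cc(OC)c1O | starting material
2 | 5-bromo-1,3-dimethoxy-2-(methoxymethoxy)benzene | COCOc1c(OC)cc(Br)cc1OC | intermediate
3 | (Z)-prop-1-en-1-ylboronic acid | C/C=C\B(O)O | starting material
4 | 1,3-dimethoxy-2-(methoxymethoxy)-5-[(Z)-prop-1-en-1-yl]benzene | C/C=C\c1cc(OC)c(OCOC)c(OC)c1 | intermediate
5 | (2S,3R)-2-[3,5-dimethoxy-4-(methoxymethoxy)phenyl]-3-methyloxirane (cis) | O1[C@@H](c2cc(OC)c(OCOC)c(OC)c2)[C@H]1C | intermediate
6 | 4-bromo-3,5-dimethoxybenzaldehyde | COc1cc(C=O)cc(OC)c1Br | starting material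
7 | 4-bromo-3-hydroxy-5-methoxybenzaldehyde | O=Cc1cc(O)c(Br)c(OC)c1 | intermediate
8 | cesium (1R,2R)-1-(2-bromo-5-formyl-3-methoxyphenoxy)-1-[3,5-dimethoxy-4-(methoxymethoxy)phenyl]propan-2-olate | O=Cc1cc(OC)c(Br)c(c1)O[C@H](c1cc(OC)c(OCOC)c(OC)c1)[C@@H](C)[O-].[Cs+] | intermediate
9 | (2R,3R)-2-[3,5-dimethoxy-4-(methoxymethoxy)phenyl]-5-methoxy-3-methyl-2,3-dihydro-1,4-benzodioxine-7-carbaldehyde | O=Cc1cc(OC)c2c(c1)O[C@H](c1cc(OC)c(OCOC)c(OC)c1)[C@@H](C)O2 | intermediate
10 | 1-phenyl-1H-tetrazole-5-thiol | Sc1nnnn1-c1ccccc1 | starting material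
11 | 5-(ethylsulfanyl)-1-phenyl-1H-tetrazole | CCSc1nnnn1-c1ccccc1 | intermediate
12 | 5-(ethylsulfonyl)-1-phenyl-1H-tetrazole | CCS(=O)(=O)c1nnnn1-c1ccccc1 | intermediate
13 | (2R,3R)-2-[3,5-dimethoxy-4-(methoxymethoxy)phenyl]-5-methoxy-3-methyl-7-[(E)-prop-1-en-1-yl]-2,3-dihydro-1,4-benzodioxine | C/C=C/c1cc(OC)c2c(c1)O[C@H](c1cc(OC)c(OCOC)c(OC)c1)[C@@H](C)O2 | intermediate
14 | 4-[(2R,3R)-5-methoxy-3-methyl-7-[(E)-prop-1-en-1-yl]-2,3-dihydro-1,4-benzodioxin-2-yl]-2,6-dimethoxyphenol | C/C=C/c1cc(OC)c2c(c1)O[C@H](c1cc(OC)c(O)c(OC)c1)[C@@H](C)O2 | target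

**Count**

Total steps: 9. Longest linear sequence: 6 steps (steps 1, 2, 3, 5, 8, 9).

**Steps most likely to fail, with fallbacks**

Step 5. The phenoxide may attack the methyl-bearing carbon C3 of the epoxide in competition with the benzylic C2, which would lead to the regioisomeric dioxane. The O-arylation may also lag behind the opening. The fallback inverts the roles of the two oxygens so that attack at the methyl-bearing carbon becomes the productive path; it sets out from 4 and comes back at 9.
- Compound 4 would be epoxidised as in step 3 but with the (R,R)-enantiomer of the manganese catalyst, to give (2R,3S)-2-[3,5-dimethoxy-4-(methoxymethoxy)phenyl]-3-methyloxirane F1.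
- Purchased 3-bromo-4-hydroxy-5-methoxybenzaldehyde (5-bromovanillin, O=Cc1cc(OC)c(O)c(Br)c1), whose phenol is the future O4 para to the formyl group, would open F1 at the methyl-bearing carbon with inversion (Cs2CO3, DMF, 100 °C). This should give 3-bromo-4-{[(1R,2R)-1-[3,5-dimethoxy-4-(methoxymethoxy)phenyl]-1-hydroxypropan-2-yl]oxy}-5-methoxybenzaldehyde F2, which would be isolated.
- An Ullmann-type intramolecular O-arylation (CuI, 1,10-phenanthroline, Cs2CO3, toluene, 110 °C) would then join the benzylic oxygen to the unactivated C8a–Br bond with retention at the carbinol carbon, to give 9.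

Step 3. The stepwise oxygen transfer may leak to the trans-epoxide through rotation of the benzylic radical, the enantioselectivity may erode on this very electron-rich arene, and the epoxide may rearrange during isolation. The fallback takes the C3 stereocenter from the chiral pool; it sets out from 2 and comes back at 5.
- Purchased (S)-2-chloropropanoyl chloride would be converted with N,O-dimethylhydroxylamine hydrochloride and pyridine (CH2Cl2, 0 °C) into the Weinreb amide (S)-2-chloro-N-methoxy-N-methylpropanamide F3.
- Bromine–lithium exchange on 2 (n-BuLi, THF, −78 °C) and addition to F3 should give (S)-2-chloro-1-[3,5-dimethoxy-4-(methoxymethoxy)phenyl]propan-1-one F4 after a mildly acidic quench.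
- Reduction with NaBH4 in MeOH at −40 °C is expected, under Felkin–Anh control with the C–Cl bond anti to the incoming hydride, to favour the syn chlorohydrin (1S,2S)-2-chloro-1-[3,5-dimethoxy-4-(methoxymethoxy)phenyl]propan-1-ol F5, which would be purified from its anti isomer.
- K2CO3 in MeOH at rt would close the ring by attack of the benzylic alkoxide on the chlorine-bearing carbon with inversion, to give 5.

Step 9. During MOM removal the acid may add solvent to, or oligomerise, the electron-rich propenylarene, or ionise the benzylic C2–O1 bond. The fallback changes the order of events so that no acid meets the alkene; it sets out from 9 and comes back at 14.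
- The MOM group would be removed from the aldehyde 9 with the same dilute HCl in MeOH/THF, to give (2R,3R)-2-(4-hydroxy-3,5-dimethoxyphenyl)-5-methoxy-3-methyl-2,3-dihydro-1,4-benzodioxine-7-carbaldehyde F6.
- Julia–Kocienski olefination of F6 with sulfone 12, using one extra equivalent of KN(SiMe3)2 in DME at −60 °C to rt to carry the phenol as its potassium phenoxide, should then give 14 directly.

**Further compounds**

F1 | step 5 | (2R,3S)-2-[3,5-dimethoxy-4-(methoxymethoxy)phenyl]-3-methyloxirane | O1[C@H](c2cc(OC)c(OCOC)c(OC)c2)[C@@H]1C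
F2 | step 5 | 3-bromo-4-{[(1R,2R)-1-[3,5-dimethoxy-4-(methoxymethoxy)phenyl]-1-hydroxypropan-2-yl]oxy}-5-methoxybenzaldehyde | O=Cc1cc(OC)c(O[C@H](C)[C@H](O)c2cc(OC)c(OCOC)c(OC)c2)c(Br)c1
F3 | step 3 | (S)-2-chloro-N-methoxy-N-methylpropanamide | C[C@H](Cl)C(=O)N(C)OC
F4 | step 3 | (S)-2-chloro-1-[3,5-dimethoxy-4-(methoxymethoxy)phenyl]propan-1-one | C[C@H](Cl)C(=O)c1cc(OC)c(OCOC)c(OC)c1
F5 | step 3 | (1S,2S)-2-chloro-1-[3,5-dimethoxy-4-(methoxymethoxy)phenyl]propan-1-ol | C[C@H](Cl)[C@@H](O)c1cc(OC)c(OCOC)c(OC)c1
F6 | step 9 | (2R,3R)-2-(4-hydroxy-3,5-dimethoxyphenyl)-5-methoxy-3-methyl-2,3-dihydro-1,4-benzodioxine-7-carbaldehyde | O=Cc1cc(OC)c2c(c1)O[C@H](c1cc(OC)c(O)c(OC)c1)[C@@H](C)O2
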